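**Retrosynthetic overview**
- The last ring is the seven-membered dioxepinone of the depsidone. It is opened at the C5–O diaryl ether bond (oxidative phenol coupling) and then at the ester between the ring A carboxyl group and O6 of ring B; the ring A ketone travels as a dioxolane.
- The plan rests on the tetrahydropyran ring (O1', spiro carbon C3 = C2', C3', C4', C5', C6'). C3'–C5' are three plain CH2 groups between the spiro carbon and the methyl-bearing C6'. The target has the lactone oxygen O2 axial and the C6' methyl equatorial, so C3 is the thermodynamic epimer and can be set by acid.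
- The pyran is therefore cut at C4'=C5' (ring-closing metathesis, then hydrogenation). The diene is a mixed ketal lactone with an allyl group on C3 and the (R)-but-3-en-2-yl group on the ketal oxygen; C6' is bought with (R)-but-3-en-2-ol.
- The mixed ketal comes from a keto acid and the alcohol. The free acid is used instead of the hindered methyl ester so that the carboxyl group can capture the oxocarbenium ion directly. Both aromatic rings derive from methyl orsellinate.
- Order of ring formation: isochromanone lactone (step 5), dihydropyran (step 6), dioxepinone (step 17).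

Key step: step 6

Remark: atom labels follow the spiro[isochromane-3,2'-pyran] skeleton of ring B: C1 (lactone carbonyl), O2, C3 (spiro carbon = C2'), C4, C4a, C5–C8, C8a; pyran O1', C3'–C6'. Ring A is the methoxy-bearing benzoate ring.
Remark: the ketal carbon is formed without control, so the mixed ketal, the metathesis product and the hydrogenation product are mixtures of C3 epimers that are carried on together. For the first two the SMILES shows the 3S epimer; for the third the spiro centre is left open.

**Ring B and the spiroketal**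

Step 1
Reactants: 1 methyl 2,4-dihydroxy-6-methylbenzoate (methyl orsellinate)
Product: 2 methyl 2,4-bis(benzyloxy)-6-methylbenzoate
Conditions: BnBr (2.4 equiv), K2CO3 (3 equiv), DMF, 60 °C
Reagents that add atoms: benzyl bromide, BrCc1ccccc1
Why: Williamson ether synthesis in warm DMF alkylates both phenoxides, the hydrogen-bonded 2-OH more slowly, and gives ethers that survive strong base and leave later by hydrogenolysis.

Step 2
Reactants: 2 methyl 2,4-bis(benzyloxy)-6-methylbenzoate
Product: 3 2,4-bis(benzyloxy)-6-methylbenzoic acid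
Conditions: KOH (10 equiv), DMSO/H2O 4:1, 90 °C; then 1 M HCl, 0 °C
Reagents that add atoms: potassium hydroxide, [K+].[OH-] (its oxygen replaces the methoxy oxygen)
Why: Saponification of a 2,6-disubstituted benzoate needs poorly solvated hydroxide in hot aqueous DMSO, which benzyl ethers tolerate, and it provides the free carboxyl group that step 5 requires.

Step 3
Reactants: 4 but-3-enoic acid
Product: 5 N-methoxy-N-methylbut-3-enamide
Conditions: MeNH(OMe)·HCl (1.1 equiv), EDC·HCl (1.2 equiv), N-methylmorpholine (2.3 equiv), CH2Cl2, 0 °C → rt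
Reagents that add atoms: N,O-dimethylhydroxylamine hydrochloride, CNOC.Cl
Why: Carbodiimide amide coupling (Weinreb amide formation) with a weak amine base at low temperature, so that the β,γ-double bond is not drawn into conjugation.

Step 4
Reactants: 3 2,4-bis(benzyloxy)-6-methylbenzoic acid; 5 N-methoxy-N-methylbut-3-enamide
Product: 7 2,4-bis(benzyloxy)-6-(2-oxopent-4-en-1-yl)benzoic acid, via dilithiated acid 6 (not isolated)
Conditions: LiN(iPr)2 (LDA, 2.3 equiv), THF, −78 → −20 °C; then 5 (1.2 equiv), −78 °C; cold 1 M HCl quench; crude product used at once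
Reagents that add atoms: none
Why: Lateral (benzylic) lithiation of the lithium carboxylate followed by Weinreb ketone synthesis; the ketone is released only at the cold acidic quench, so the allyl ketone never meets base and should stay unconjugated (7 may sit partly as its ring-closed lactol tautomer, which also shields the ketone).

Step 5
Reactants: 7 2,4-bis(benzyloxy)-6-(2-oxopent-4-en-1-yl)benzoic acid; 8 (R)-but-3-en-2-ol
Product: 9 (3S)-6,8-bis(benzyloxy)-3-{[(2R)-but-3-en-2-yl]oxy}-3-(prop-2-en-1-yl)-3,4-dihydro-1H-isochromen-1-one, together with its 3R epimer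
Conditions: 8 (5 equiv), Tf2NH (5 mol %), 4 Å molecular sieves, CH2Cl2, −40 → 0 °C; Et3N quench; chromatography on Et3N-washed silica
Reagents that add atoms: none
Why: Acid-catalysed pseudo-ester (mixed ketal lactone) formation: the alcohol adds to the ketone, loss of water gives an oxocarbenium ion, and the neighbouring carboxyl group closes the six-membered lactone on it at low temperature; the ketal carbon forms without facial control, which is harmless because C3 is corrected in step 8, and the carbinol centre of 8 is not touched.

Step 6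
Reactants: 9 (3S)-6,8-bis(benzyloxy)-3-{[(2R)-but-3-en-2-yl]oxy}-3-(prop-2-en-1-yl)-3,4-dihydro-1H-isochromen-1-one (epimer mixture at C3)
Product: 10 (3S,6'R)-6,8-bis(benzyloxy)-6'-methyl-3',6'-dihydrospiro[isochromane-3,2'-pyran]-1-one, together with its 3R epimer
Conditions: second-generation Grubbs catalyst RuCl2(=CHPh)(H2IMes)(PCy3) (5 mol %), 1,4-benzoquinone (10 mol %), CH2Cl2 (0.01 M), 40 °C, argon stream
Reagents that add atoms: none
Why: The ruthenium benzylidene loads onto the less hindered allyl alkene of 9, the new alkylidene undergoes [2+2] cycloaddition with the vinyl group of the but-3-en-2-yl ether to a ruthenacyclobutane, and cycloreversion releases 10 and, on turnover, ethene. The closest known reaction type is ring-closing metathesis of dienes tethered through a ketal carbon to unsaturated spiroketals. The one ring closed is the six-membered 3',6'-dihydro-2H-pyran, formed by joining C4' and C5' of a 1,7-diene on the existing isochromanone. No stereocentre is created: the ring alkene can only be cis, C6' comes unchanged from 8 and C3 from step 5. The selectivity needed is ring closure over oligomerisation and over alkene migration; both monosubstituted alkenes hang on one quaternary ketal carbon (gem-disubstituent effect), the solution is dilute, and benzoquinone intercepts ruthenium hydrides. Both C3 epimers of 9 should cyclise, so the mixture is carried through.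

Step 7
Reactants: 10 (3S,6'R)-6,8-bis(benzyloxy)-6'-methyl-3',6'-dihydrospiro[isochromane-3,2'-pyran]-1-one (epimer mixture at C3)
Product: 11 (6'R)-6,8-dihydroxy-6'-methyl-3',4',5',6'-tetrahydrospiro[isochromane-3,2'-pyran]-1-one, mixture of C3 epimers
Conditions: H2 (1 atm), Pd/C (zerovalent palladium on carbon, 10 wt %), EtOAc, rt
Reagents that add atoms: none
Why: Heterogeneous catalytic hydrogenation saturates the cis-disubstituted ring alkene and hydrogenolyses both benzyl ethers under neutral conditions that leave the ketal lactone intact; the alkene should be reduced before it can migrate toward C6', so that centre stays R.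

Step 8
Reactants: 11 (6'R)-6,8-dihydroxy-6'-methyl-3',4',5',6'-tetrahydrospiro[isochromane-3,2'-pyran]-1-one (C3 epimers)
Product: 12 (3S,6'R)-6,8-dihydroxy-6'-methyl-3',4',5',6'-tetrahydrospiro[isochromane-3,2'-pyran]-1-one
Conditions: camphor-10-sulfonic acid (10 mol %), CH2Cl2, rt
Reagents that add atoms: none
Why: Acid-catalysed spiroketal equilibration under thermodynamic control: protonation ionises the C3–O2 bond to a pyranyl oxocarbenium ion with the carboxylic acid still tethered, and reclosure should funnel both epimers into the one with O2 axial on the pyran chair (anomeric effect) and C4 and the C6' methyl equatorial, which is 3S.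

**Ring A acid**

Step 9
Reactants: 1 methyl 2,4-dihydroxy-6-methylbenzoate
Product: 13 methyl 2-hydroxy-4-methoxy-6-methylbenzoate
Conditions: MeI (1.05 equiv), K2CO3 (1.1 equiv), acetone, rt → 56 °C
Reagents that add atoms: iodomethane, CI
Why: Williamson methylation is selective for the 4-OH, which is the more acidic and is free, whereas the 2-OH is tied to the ester carbonyl by a hydrogen bond.

Step 10
Reactants: 13 methyl 2-hydroxy-4-methoxy-6-methylbenzoate
Product: 14 methyl 2-(benzyloxy)-4-methoxy-6-methylbenzoate
Conditions: BnBr (1.3 equiv), K2CO3 (2 equiv), DMF, 70 °C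
Reagents that add atoms: benzyl bromide, BrCc1ccccc1
Why: Williamson benzylation of the chelated phenol in warm DMF installs a group that tolerates the lithium amide and hot hydroxide and leaves by hydrogenolysis in step 16.

Step 11
Reactants: 15 hexanoyl chloride
Product: 16 N-methoxy-N-methylhexanamide
Conditions: MeNH(OMe)·HCl (1.1 equiv), pyridine (2.2 equiv), CH2Cl2, 0 °C → rt
Reagents that add atoms: N,O-dimethylhydroxylamine hydrochloride, CNOC.Cl
Why: Acylation of the amine by the acid chloride (Weinreb amide formation) is a standard, clean amide synthesis.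

Step 12
Reactants: 14 methyl 2-(benzyloxy)-4-methoxy-6-methylbenzoate; 16 N-methoxy-N-methylhexanamide
Product: 18 methyl 2-(benzyloxy)-4-methoxy-6-(2-oxoheptyl)benzoate, via benzylic lithium species 17 (not isolated)
Conditions: LiN(iPr)2 (LDA, 1.5 equiv), THF, −78 °C; then 16 (1.2 equiv), −78 °C; 1 M HCl quench
Reagents that add atoms: none
Why: Lateral lithiation of the ortho-toluate (benzylic anion stabilised by the ortho ester) and Weinreb ketone synthesis, which stops at the ketone because the amide adduct holds until work-up.

Step 13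
Reactants: 18 methyl 2-(benzyloxy)-4-methoxy-6-(2-oxoheptyl)benzoate
Product: 19 methyl 2-(benzyloxy)-4-methoxy-6-[(2-pentyl-1,3-dioxolan-2-yl)methyl]benzoate
Conditions: Me3SiOCH2CH2OSiMe3 (2 equiv), Me3SiOTf (5 mol %), CH2Cl2, −78 → −20 °C; pyridine quench
Reagents that add atoms: 1,2-bis(trimethylsilyloxy)ethane, C[Si](C)(C)OCCO[Si](C)(C)C
Why: Silyl-transfer ketalisation forms the dioxolane at low temperature without protic acid, so the keto ester is not cyclised to an isocoumarin; the ketone must be masked because its enol would otherwise displace the ring B phenol from the later aryl ester.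

Step 14
Reactants: 19 methyl 2-(benzyloxy)-4-methoxy-6-[(2-pentyl-1,3-dioxolan-2-yl)methyl]benzoate
Product: 20 2-(benzyloxy)-4-methoxy-6-[(2-pentyl-1,3-dioxolan-2-yl)methyl]benzoic acid
Conditions: KOH (10 equiv), DMSO/H2O 4:1, 90 °C; then 1 M HCl to pH 4, 0 °C, immediate extraction
Reagents that add atoms: potassium hydroxide, [K+].[OH-] (its oxygen replaces the methoxy oxygen)
Why: Saponification of the hindered benzoate in hot aqueous DMSO; dioxolane, benzyl ether and methyl ether are stable to base, and the cold, mildly acidic work-up should spare the ketal.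

**Union and depsidone closure**

Step 15
Reactants: 12 (3S,6'R)-6,8-dihydroxy-6'-methyl-3',4',5',6'-tetrahydrospiro[isochromane-3,2'-pyran]-1-one; 20 2-(benzyloxy)-4-methoxy-6-[(2-pentyl-1,3-dioxolan-2-yl)methyl]benzoic acid
Product: 21 (3S,6'R)-8-hydroxy-6'-methyl-1-oxo-3',4',5',6'-tetrahydrospiro[isochromane-3,2'-pyran]-6-yl 2-(benzyloxy)-4-methoxy-6-[(2-pentyl-1,3-dioxolan-2-yl)methyl]benzoate
Conditions: DCC (1.1 equiv), DMAP (0.1 equiv), CH2Cl2, 0 °C → rt
Reagents that add atoms: none
Why: Steglich esterification should be regioselective for the 6-OH, because the 8-OH is held in a hydrogen bond to the lactone carbonyl and is the poorer nucleophile; both ketals are inert to these neutral conditions.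

Step 16
Reactants: 21 depside benzyl ether
Product: 22 (3S,6'R)-8-hydroxy-6'-methyl-1-oxo-3',4',5',6'-tetrahydrospiro[isochromane-3,2'-pyran]-6-yl 2-hydroxy-4-methoxy-6-[(2-pentyl-1,3-dioxolan-2-yl)methyl]benzoate
Conditions: H2 (1 atm), Pd/C (zerovalent palladium on carbon, 10 wt %), EtOAc, rt
Reagents that add atoms: none
Why: Hydrogenolysis of the aryl benzyl ether frees the ring A phenol under neutral conditions that leave the aryl ester, the dioxolane and the spiroketal lactone alone.

Step 17
Reactants: 22 depside diphenol
Product: 23 dioxolane-protected depsidone (the ethylene ketal of the target at the side-chain ketone)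
Conditions: activated MnO2 (15 equiv), CH2Cl2, rt, dark
Reagents that add atoms: none
Why: Oxidative phenol coupling (biomimetic depside-to-depsidone closure): one-electron oxidation gives phenoxyl radicals, the ring A oxygen couples with C5 of ring B (para to the 8-OH and reachable through a seven-membered ring), and the cyclohexadienone tautomerises back to the phenol.

Step 18
Reactants: 23 dioxolane-protected depsidone
Product: 24 CNP0301127.1 (target)
Conditions: 1 M aq. HCl–THF 1:4, rt
Reagents that add atoms: water, O
Why: Acid-catalysed hydrolysis of the dioxolane frees the 2-oxoheptyl ketone; the same acid can only hold the spiro carbon in its thermodynamic 3S configuration, and the conditions are mild enough for the depsidone ester.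

**Compound list**
1 | methyl 2,4-dihydroxy-6-methylbenzoate (methyl orsellinate) | COC(=O)c1c(C)cc(O)cc1O | starting material
2 | methyl 2,4-bis(benzyloxy)-6-methylbenzoate | COC(=O)c1c(C)cc(OCc2ccccc2)cc1OCc1ccccc1 | intermediate
3 | 2,4-bis(benzyloxy)-6-methylbenzoic acid | OC(=O)c1c(C)cc(OCc2ccccc2)cc1OCc1ccccc1 | intermediate
4 | but-3-enoic acid | C=CCC(O)=O | starting material
5 | N-methoxy-N-methylbut-3-enamide | C=CCC(=O)N(C)OC | intermediate
6 | lithium 2,4-bis(benzyloxy)-6-(lithiomethyl)benzoate (dilithiated acid, not isolated) | [Li]Cc1cc(OCc2ccccc2)cc(OCc2ccccc2)c1C(=O)O[Li] | intermediate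
7 | 2,4-bis(benzyloxy)-6-(2-oxopent-4-en-1-yl)benzoic acid | C=CCC(=O)Cc1cc(OCc2ccccc2)cc(OCc2ccccc2)c1C(O)=O | intermediate
8 | (R)-but-3-en-2-ol | C=C[C@@H](C)O | starting material
9 | (3S)-6,8-bis(benzyloxy)-3-{[(2R)-but-3-en-2-yl]oxy}-3-(prop-2-en-1-yl)-3,4-dihydro-1H-isochromen-1-one (3S epimer drawn; the 3R epimer accompanies it) | C(c1ccccc1)Oc1cc(OCc2ccccc2)c2c(c1)C[C@](O[C@H](C)C=C)(CC=C)OC2=O | intermediate
10 | (3S,6'R)-6,8-bis(benzyloxy)-6'-methyl-3',6'-dihydrospiro[isochromane-3,2'-pyran]-1-one (3S epimer drawn; the 3R epimer accompanies it) | C(c1ccccc1)Oc1cc(OCc2ccccc2)c2c(c1)C[C@]1(CC=C[C@@H](C)O1)OC2=O | intermediate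
11 | (6'R)-6,8-dihydroxy-6'-methyl-3',4',5',6'-tetrahydrospiro[isochromane-3,2'-pyran]-1-one, mixture of C3 epimers | Oc1cc(O)c2c(c1)CC1(CCC[C@@H](C)O1)OC2=O | intermediate
12 | (3S,6'R)-6,8-dihydroxy-6'-methyl-3',4',5',6'-tetrahydrospiro[isochromane-3,2'-pyran]-1-one | Oc1cc(O)c2c(c1)C[C@]1(CCC[C@@H](C)O1)OC2=O | intermediate
13 | methyl 2-hydroxy-4-methoxy-6-methylbenzoate | COC(=O)c1c(C)cc(OC)cc1O | intermediate
14 | methyl 2-(benzyloxy)-4-methoxy-6-methylbenzoate | COC(=O)c1c(C)cc(OC)cc1OCc1ccccc1 | intermediate
15 | hexanoyl chloride | CCCCCC(Cl)=O | starting material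
16 | N-methoxy-N-methylhexanamide | CCCCCC(=O)N(C)OC | intermediate
17 | methyl 2-(benzyloxy)-6-(lithiomethyl)-4-methoxybenzoate (not isolated) | [Li]Cc1cc(OC)cc(OCc2ccccc2)c1C(=O)OC | intermediate
18 | methyl 2-(benzyloxy)-4-methoxy-6-(2-oxoheptyl)benzoate | CCCCCC(=O)Cc1cc(OC)cc(OCc2ccccc2)c1C(=O)OC | intermediate
19 | methyl 2-(benzyloxy)-4-methoxy-6-[(2-pentyl-1,3-dioxolan-2-yl)methyl]benzoate | CCCCCC1(Cc2cc(OC)cc(OCc3ccccc3)c2C(=O)OC)OCCO1 | intermediate
20 | 2-(benzyloxy)-4-methoxy-6-[(2-pentyl-1,3-dioxolan-2-yl)methyl]benzoic acid | CCCCCC1(Cc2cc(OC)cc(OCc3ccccc3)c2C(O)=O)OCCO1 | intermediate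
21 | (3S,6'R)-8-hydroxy-6'-methyl-1-oxo-3',4',5',6'-tetrahydrospiro[isochromane-3,2'-pyran]-6-yl 2-(benzyloxy)-4-methoxy-6-[(2-pentyl-1,3-dioxolan-2-yl)methyl]benzoate | CCCCCC1(Cc2cc(OC)cc(OCc3ccccc3)c2C(=O)Oc2cc(O)c3c(c2)C[C@]2(CCC[C@@H](C)O2)OC3=O)OCCO1 | intermediate
22 | (3S,6'R)-8-hydroxy-6'-methyl-1-oxo-3',4',5',6'-tetrahydrospiro[isochromane-3,2'-pyran]-6-yl 2-hydroxy-4-methoxy-6-[(2-pentyl-1,3-dioxolan-2-yl)methyl]benzoate | CCCCCC1(Cc2cc(OC)cc(O)c2C(=O)Oc2cc(O)c3c(c2)C[C@]2(CCC[C@@H](C)O2)OC3=O)OCCO1 | intermediate
23 | dioxolane-protected depsidone (ethylene ketal of the target at the side-chain ketone; ring A oxygen bonded to C5 of ring B) | CCCCCC1(Cc2cc(OC)cc3c2C(=O)Oc2cc(O)c4c(c2O3)C[C@]2(CCC[C@@H](C)O2)OC4=O)OCCO1 | intermediate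
24 | CNP0301127.1, (3S,6'R) spiroketal depsidone | CCCCCC(=O)Cc1cc(OC)cc2c1C(=O)Oc1cc(O)c3c(c1O2)C[C@]1(CCC[C@@H](C)O1)OC3=O | target

**Step count**
Total: 18 steps. Longest linear sequence: 11 steps (1, 2, 4, 5, 6, 7, 8, 15, 16, 17, 18).

**Steps most likely to fail**

1. Step 17 (oxidative diaryl ether closure). Both phenols are hydrogen-bonded to carbonyl groups and may resist oxidation. Coupling may go to C7 (ortho to the 8-OH) instead of C5. The product, a hydroquinone monoaryl ether, may be oxidised further. Fallback, setting out from 12 and coming back at 23: the ether is made by metal-catalysed C–O coupling instead of phenol oxidation.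
 - Chlorination of 12 with SO2Cl2 (1.0 equiv, Et2O, 0 °C) at C5, the position para to the hydrogen-bonded 8-OH, should give (3S,6'R)-5-chloro-6,8-dihydroxy-6'-methyl-3',4',5',6'-tetrahydrospiro[isochromane-3,2'-pyran]-1-one F1.
 - Steglich esterification of the 6-OH of F1 with 20 (DCC, DMAP, CH2Cl2) gives the chloro depside benzyl ether F2.
 - Hydrogenolysis (H2, Pd/C, EtOAc, stopped once the benzyl ether is gone, since the aryl chloride is reduced far more slowly in neutral solvent) gives the chloro depside diphenol F3.
 - Intramolecular palladium-catalysed diaryl ether formation (Pd(OAc)2, tBuXPhos, K3PO4, toluene, 100 °C) joins the ring A phenol to C5 and delivers 23.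

2. Step 5 (mixed ketal lactone). The exchange with a hindered secondary alcohol may be incomplete. The lactol form may be dehydrated toward an isocoumarin. The allyl double bond may migrate into conjugation under acid. Fallback, setting out from 7 and 8 and coming back at 9: equilibrium dehydration is replaced by irreversible silyl transfer.
 - 8 is silylated (Me3SiCl, imidazole, pentane) to (R)-(but-3-en-2-yloxy)trimethylsilane F4.
 - 7 is converted under neutral conditions (N-methyl-N-(trimethylsilyl)trifluoroacetamide, CH2Cl2, volatiles removed) into trimethylsilyl 2,4-bis(benzyloxy)-6-(2-oxopent-4-en-1-yl)benzoate F5.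
 - F5, F4 (1.5 equiv) and Me3SiOTf (5 mol %) in CH2Cl2 at −78 °C should undergo silyl-transfer ketalisation: the silyl carboxylate captures the oxocarbenium ion and hexamethyldisiloxane is the sink, as in the formation of 1,3-dioxolan-4-ones from bis-silylated α-hydroxy acids and ketones. This gives 9.

3. Step 4 (lateral acylation). The benzylic dianion may take a proton from the acidic α-CH2 of the β,γ-unsaturated amide instead of adding, and the double bond may shift toward conjugation. Fallback, setting out from 3 and coming back at 7: the allyl group is brought in as a nucleophile, not inside the acylating agent.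
 - The dianion 6 is added to N-methoxy-N-methylcarbamoyl chloride (THF, −78 °C) to give 2,4-bis(benzyloxy)-6-{2-[methoxy(methyl)amino]-2-oxoethyl}benzoic acid F6.
 - CH2=CHCH2MgBr (2.5 equiv, THF, −78 °C; cold 1 M HCl quench) adds once to the Weinreb amide of F6 and releases 7 only on work-up.

**Further compounds**
F1 | step 17 | (3S,6'R)-5-chloro-6,8-dihydroxy-6'-methyl-3',4',5',6'-tetrahydrospiro[isochromane-3,2'-pyran]-1-one | Oc1cc(O)c2c(c1Cl)C[C@]1(CCC[C@@H](C)O1)OC2=O
F2 | step 17 | chloro depside benzyl ether (6-O ester of F1 with 20) | CCCCCC1(Cc2cc(OC)cc(OCc3ccccc3)c2C(=O)Oc2cc(O)c3c(c2Cl)C[C@]2(CCC[C@@H](C)O2)OC3=O)OCCO1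
F3 | step 17 | chloro depside diphenol | CCCCCC1(Cc2cc(OC)cc(O)c2C(=O)Oc2cc(O)c3c(c2Cl)C[C@]2(CCC[C@@H](C)O2)OC3=O)OCCO1
F4 | step 5 | (R)-(but-3-en-2-yloxy)trimethylsilane | C=C[C@@H](C)O[Si](C)(C)C
F5 | step 5 | trimethylsilyl 2,4-bis(benzyloxy)-6-(2-oxopent-4-en-1-yl)benzoate | C=CCC(=O)Cc1cc(OCc2ccccc2)cc(OCc2ccccc2)c1C(=O)O[Si](C)(C)C
F6 | step 4 | 2,4-bis(benzyloxy)-6-{2-[methoxy(methyl)amino]-2-oxoethyl}benzoic acid | CON(C)C(=O)Cc1cc(OCc2ccccc2)cc(OCc2ccccc2)c1C(O)=O
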